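**Retrosynthetic overview**

1. The acid comes from its methyl ester. The ester is cut at the C14–C15 (sp2–sp3) bond and at C14–CH3. This gives a bicyclic 1,1-dichloroalkene (C1–C14), a triene ester (C15–C22 plus CO2Me, used as its 9-BBN adduct) and Me2Zn, all joined in one flask.
2. Enabling feature: C14 is the fully substituted terminus of the C13=C14 olefin, remote from the rings. It carries two carbon ligands, C15H2 trans and CH3 cis to C12. Written as CCl2 it has no geometry, and its two C–Cl bonds differ only in their relation to the C12–C11–C9 (ring B) chain, so replacing them in order fixes the 13E geometry. The C15=C16 vinyl end is the only monosubstituted olefin of the other half.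
3. Bicyclic half: the dichloroalkene comes from a C13 aldehyde. The aldehyde comes from a C9 radical plus acrolein (C9–C11 bond), the radical from a 9β-bromo-8α-ol, the bromohydrin from a C8=C9 olefin, and the olefin from a C9 ketone.
4. Ring order: ring B is bought as (S)-carvone. Ring A is closed second, onto C5 and C10, by a Diels–Alder reaction with a 2-silyloxydiene that carries the C4 gem-dimethyl group, giving the A/B-cis fusion. The C7 isopropenyl stereocentre controls C5 and C10 and is then erased; C5 and C10 control C8 and C9.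
5. Chain half: geranyl acetate, elaborated by selective ozonolysis, two Wittig reactions and an allylic oxidation.

Key step: step 16

Remark: the SMILES is read literally as (5S,8R,9R,10S), so H-5 is cis to CH3-10 (A/B cis-decalin); CH3-10, H-5, the C9 side chain and CH3-8 lie on one face (called β), and HO-8 and H-9 on the other (α); polypodane numbering (C1–C10 decalin, C11–C22 chain) is used for all intermediates.

**Route**

Step 1
Reactants: 1 4-methylpent-1-en-3-one (isopropyl vinyl ketone)
Product: 2 tert-butyl(dimethyl)[(4-methylpenta-1,3-dien-3-yl)oxy]silane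
Conditions: TBSOTf, Et3N, CH2Cl2, 0 °C
Reagents that add atoms: tert-butyldimethylsilyl triflate, CC(C)(C)[Si](C)(C)OS(=O)(=O)C(F)(F)F
Why: Silyl enol ether formation by soft enolisation; the only α-hydrogen of 1 is the isopropyl C–H, so only the cross-conjugated 2-silyloxydiene can form.

Step 2
Reactants: 2 tert-butyl(dimethyl)[(4-methylpenta-1,3-dien-3-yl)oxy]silane; 3 (S)-(+)-carvone
Product: 4 Diels–Alder adduct: A/B-cis 3-(TBSO)-7β-isopropenyl-4,4,10β-trimethyl-5β-H-octal-2-en-9-one
Conditions: AlBr3/AlMe3 (5:1, 20 mol %), PhMe/CH2Cl2, −20 to 0 °C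
Reagents that add atoms: none
Why: Lewis-acid-catalysed Diels–Alder reaction of a 2-silyloxydiene with a 2-methylcycloalkenone, in which the nucleophilic CMe2 terminus next to C–OSi bonds to the enone β-carbon C5 and the CH2 terminus to C10 (para orientation, which also avoids adjacent quaternary carbons), suprafacial addition makes H-5 cis to CH3-10 (locked, since C5 is not α to a carbonyl), and approach anti to the C7 isopropenyl group fixes the absolute configuration of C5 and C10.

Step 3
Reactants: 4 Diels–Alder adduct
Product: 6 8ξ-methyl ketone (4 methylated at C8; both C8 epimers serve), via lithium enolate 5 (not isolated)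
Conditions: LiN(iPr)2, THF, −78 °C; MeI, −78 to 0 °C
Reagents that add atoms: iodomethane, CI
Why: Kinetic enolate alkylation; C10 is quaternary, so the C9 ketone can be deprotonated only at C8, the C3 carbonyl stays masked as its enol silane, and the configuration at C8 does not matter because C8 becomes sp2 in step 6.

Step 4
Reactants: 6 8ξ-methyl ketone
Product: 7 3,3-ethylenedioxy-7β-isopropenyl-4,4,8ξ,10β-tetramethyl-5β-H-decalin-9-one
Conditions: HOCH2CH2OH, p-TsOH·H2O (5 mol %), benzene, 4 Å MS, 40 °C
Reagents that add atoms: ethylene glycol, OCCO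
Why: Acid-catalysed ketalisation; protonation of the enol silane at C2 unmasks C3, which is captured by the glycol, while the C9 ketone, flanked by a quaternary and a tertiary carbon (a 2,2,6-trisubstituted cyclohexanone), is too hindered to ketalise.

Step 5
Reactants: 7 3,3-ethylenedioxy-7β-isopropenyl-4,4,8ξ,10β-tetramethyl-5β-H-decalin-9-one
Product: 9 3,3-ethylenedioxy-4,4,8ξ,10β-tetramethyl-5β-H-decalin-9-one, via α-methoxyhydroperoxide 8 (not isolated)
Conditions: O3, MeOH, −78 °C; then PhSH, FeSO4·7H2O, −78 °C to rt
Reagents that add atoms: none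
Why: Hydrodealkenylative C(sp3)–C(sp2) fragmentation; ozonolysis in methanol gives 8, reduction by divalent iron gives an alkoxyl radical whose β-scission expels methyl acetate, and the secondary C7 radical takes hydrogen from PhSH, which erases the spent control stereocentre without touching C5 or C10.

Step 6
Reactants: 9 3,3-ethylenedioxy-4,4,8ξ,10β-tetramethyl-5β-H-decalin-9-one
Product: 11 3,3-ethylenedioxy-4,4,8,10β-tetramethyl-5β-H-octal-8-en-9-yl triflate, via potassium enolate 10 (not isolated)
Conditions: KN(SiMe3)2, THF, −78 to 0 °C; PhNTf2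
Reagents that add atoms: N-phenylbis(trifluoromethanesulfonimide), O=S(=O)(N(c1ccccc1)S(=O)(=O)C(F)(F)F)C(F)(F)F
Why: Enol triflate formation; C8–H is the only enolisable position of 9, so a single tetrasubstituted C8=C9 enol triflate results, as is routine for 2,2,6-trisubstituted cyclohexanones.

Step 7
Reactants: 11 3,3-ethylenedioxy-4,4,8,10β-tetramethyl-5β-H-octal-8-en-9-yl triflate
Product: 13 (4aR,8aS)-1,1,4a,6-tetramethyl-3,4,4a,7,8,8a-hexahydronaphthalen-2(1H)-one (4,4,8,10β-tetramethyl-5β-H-octal-8-en-3-one), via ketal alkene 12 (not isolated)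
Conditions: Pd(OAc)2 (5 mol %), PPh3 (10 mol %), HCO2H, Et3N, DMF, 60 °C; then 1 M HCl, THF, rt
Reagents that add atoms: water, O
Why: Palladium-catalysed formate reduction of an enol triflate (oxidative addition, decarboxylation of formate to Pd–H, reductive elimination) replaces OTf by H without moving the double bond, and the acidic work-up hydrolyses the strained neopentyl dioxolane before any acid-sensitive tertiary alcohol is present.

Step 8
Reactants: 13 4,4,8,10β-tetramethyl-5β-H-octal-8-en-3-one
Product: 14 9β-bromo-8α-hydroxy-4,4,8β,10β-tetramethyl-5β-H-decalin-3-one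
Conditions: NBS, acetone/H2O, 0 °C, dark
Reagents that add atoms: N-bromosuccinimide, O=C1CCC(=O)N1Br; water, O
Why: Bromohydrin formation; Br+ is taken up on the convex β face (the α face is covered by ring A and the pseudo-axial C1) and water opens the bromonium ion anti at the tertiary C8 (Markovnikov, trans-diaxial), which sets 8α-OH and 8β-CH3 (8R) and places bromine 9β.

Step 9
Reactants: 14 9β-bromo-8α-hydroxy-4,4,8β,10β-tetramethyl-5β-H-decalin-3-one
Product: 15 3-(8α-hydroxy-4,4,8β,10β-tetramethyl-3-oxo-5β-H-decalin-9β-yl)propanal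
Conditions: acrolein (5 equiv), (Me3Si)3SiH (slow addition), AIBN (cat.), PhMe, 80 °C
Reagents that add atoms: acrolein, C=CC=O
Why: Giese reaction; bromine abstraction gives the secondary C9 radical, whose α face is blocked by the two flanking axial groups (C1 on C10, HO on C8) and by ring A, so acrolein is attacked from the β face (C11 β, H-9 α, 9R) and the resulting α-formyl radical is reduced by the silane.

Step 10
Reactants: 15 3-(8α-hydroxy-4,4,8β,10β-tetramethyl-3-oxo-5β-H-decalin-9β-yl)propanal
Product: 16 9β-(4,4-dichlorobut-3-enyl)-8α-hydroxy-4,4,8β,10β-tetramethyl-5β-H-decalin-3-one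
Conditions: (EtO)2P(O)CCl3 (2.2 equiv), n-BuLi (2.2 equiv), THF/Et2O, −100 °C; then 15, −100 °C to rt
Reagents that add atoms: diethyl (trichloromethyl)phosphonate, CCOP(=O)(OCC)C(Cl)(Cl)Cl
Why: Horner–Wadsworth–Emmons-type dichloromethylenation; the lithiated dichloromethylphosphonate adds to the aldehyde far faster than to the neopentyl C3 ketone and loss of phosphate gives the 1,1-dichloroalkene, one equivalent of carbanion being spent on HO-8, which is recovered on work-up.

Step 11
Reactants: 17 geranyl acetate
Product: 19 (E)-6-acetoxy-4-methylhex-4-enal, via secondary ozonide 18 (not isolated)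
Conditions: O3 (1 equiv), CH2Cl2, −78 °C; Me2S, −78 °C to rt
Reagents that add atoms: ozone, [O-][O+]=O
Why: Chemoselective ozonolysis; the remote isopropylidene double bond is more electron-rich than the one deactivated by the allylic acetate, so one equivalent of ozone cleaves only the chain end and Me2S reduces the ozonide.

Step 12
Reactants: 19 (E)-6-acetoxy-4-methylhex-4-enal
Product: 20 methyl (2E,6E)-8-acetoxy-2,6-dimethylocta-2,6-dienoate
Conditions: Ph3P=C(CH3)CO2CH3, CH2Cl2, rt
Reagents that add atoms: methyl 2-(triphenylphosphoranylidene)propanoate, COC(=O)C(C)=P(c1ccccc1)(c1ccccc1)c1ccccc1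
Why: Wittig reaction with a stabilised α-methyl ylide, which should give the (E)-2-methyl-2-enoate (the C21=C22 geometry).

Step 13
Reactants: 20 methyl (2E,6E)-8-acetoxy-2,6-dimethylocta-2,6-dienoate
Product: 21 methyl (2E,6E)-8-hydroxy-2,6-dimethylocta-2,6-dienoate
Conditions: K2CO3 (cat.), MeOH, 0 °C
Reagents that add atoms: none
Why: Base-catalysed transesterification (methanolysis) removes the primary allylic acetate, while the conjugated methyl ester can only exchange methoxide for methoxide.

Step 14
Reactants: 21 methyl (2E,6E)-8-hydroxy-2,6-dimethylocta-2,6-dienoate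
Product: 22 methyl (2E,6E)-2,6-dimethyl-8-oxoocta-2,6-dienoate
Conditions: MnO2, CH2Cl2, rt
Reagents that add atoms: none
Why: Allylic alcohol oxidation with MnO2, which is selective for allylic alcohols and should give the (E)-enal without over-oxidation.

Step 15
Reactants: 22 methyl (2E,6E)-2,6-dimethyl-8-oxoocta-2,6-dienoate
Product: 23 methyl (2E,6E)-2,6-dimethylnona-2,6,8-trienoate
Conditions: CH3PPh3Br, KN(SiMe3)2, THF, 0 °C; then 22, −78 to 0 °C
Reagents that add atoms: methyltriphenylphosphonium bromide, C[P+](c1ccccc1)(c1ccccc1)c1ccccc1.[Br-]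
Why: Wittig methylenation; the non-stabilised ylide reacts with the aldehyde at low temperature far faster than with the hindered enoate and leaves the trisubstituted olefin geometries untouched.

Step 16
Reactants: 16 9β-(4,4-dichlorobut-3-enyl)-8α-hydroxy-4,4,8β,10β-tetramethyl-5β-H-decalin-3-one; 23 methyl (2E,6E)-2,6-dimethylnona-2,6,8-trienoate
Product: 26 myrrhanone B methyl ester (5S,8R,9R,10S; 13E,17E,21E), via B-alkyl-9-BBN 24 (not isolated), via (Z)-chloroalkene 25 (not isolated)
Conditions: 23 (1.2 equiv), 9-BBN-H (1.1 equiv), THF, 0 °C to rt; then 16 (1.0 equiv), Pd2(dba)3 (2.5 mol %), XantPhos (5 mol %), K3PO4 (3 equiv), THF, 65 °C; then Pd(PtBu3)2 (5 mol %), Me2Zn (3 equiv, PhMe), 50 °C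
Reagents that add atoms: dimethylzinc, C[Zn]C
Why: 9-BBN-H adds only to the monosubstituted C15=C16 terminus of the diene of 23 (boron on C15; the trisubstituted olefins are too hindered and the enoate too electron-poor), giving the primary borane 24. Zerovalent palladium carrying the wide-bite-angle XantPhos inserts only into the C14–Cl bond of 16 that is trans to the C12 chain (the less hindered one, cis to H-13), and transmetalation from the phosphate-activated borane followed by reductive elimination forms C14–C15 with retention; this is a B-alkyl Suzuki–Miyaura mono-coupling of a 1,1-dichloro-1-alkene, which should stop at (Z)-chloroalkene 25 because this catalyst does not activate the remaining hindered C–Cl bond. The electron-rich Pd(PtBu3)2 added next does insert into that bond and Me2Zn replaces Cl by CH3 with retention (Negishi coupling of an alkenyl chloride), so C15 ends trans and CH3 cis to C12, which is the 13E olefin. No ring is closed and no sp3 stereocentre is created; the one stereo-element made, the C13=C14 geometry, is controlled by the steric difference between the two geminal chlorines. Chemoselectivity (C3 ketone, tertiary HO-8 and enoate untouched) is secured by the mild boron and zinc nucleophiles, the neopentyl position of C3=O, the absence of residual B–H (23 in excess over 9-BBN-H) and one extra equivalent of Me2Zn for the hydroxyl proton. In one flask the operation joins the C18 and C11 halves and the last methyl carbon, completing the C30 skeleton and its last olefin geometry from a precursor that has no stereodefined vinyl halide.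

Step 17
Reactants: 26 myrrhanone B methyl ester
Product: 28 myrrhanone B as drawn: (2E,6E,10E)-13-[(1R,2R,4aS,8aS)-2-hydroxy-2,5,5,8a-tetramethyl-6-oxodecahydronaphthalen-1-yl]-2,6,10-trimethyltrideca-2,6,10-trienoic acid, via lithium carboxylate 27 (not isolated)
Conditions: LiOH, THF/MeOH/H2O, 40 °C; then 1 M HCl to pH 4, 0 °C
Reagents that add atoms: lithium hydroxide, [Li+].[OH-]
Why: Saponification (acyl–oxygen ester hydrolysis) followed by mild acidification; no stereocentre is α to a carbonyl group (C2 is the only enolisable position of the C3 ketone) and the tertiary alcohol never meets strong acid.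

**Compound list**

1 | 4-methylpent-1-en-3-one | C=CC(=O)C(C)C | starting material
2 | tert-butyl(dimethyl)[(4-methylpenta-1,3-dien-3-yl)oxy]silane | C=CC(O[Si](C)(C)C(C)(C)C)=C(C)C | intermediate
3 | (S)-(+)-carvone | CC1=CC[C@@H](CC1=O)C(C)=C | starting material
4 | Diels–Alder adduct (A/B cis, 3-OTBS, Δ2, 9-one, 7β-isopropenyl) | O=C1[C@@]2(C)CC=C(O[Si](C)(C)C(C)(C)C)C(C)(C)[C@H]2C[C@H](C(C)=C)C1 | intermediate
5 | lithium C8=C9 enolate of 4 | [Li]OC=1[C@@]2(C)CC=C(O[Si](C)(C)C(C)(C)C)C(C)(C)[C@H]2C[C@H](C(C)=C)C=1 | intermediate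
6 | 8ξ-methyl ketone | O=C1[C@@]2(C)CC=C(O[Si](C)(C)C(C)(C)C)C(C)(C)[C@H]2C[C@H](C(C)=C)C1C | intermediate
7 | C3 ethylene ketal, 7β-isopropenyl, 9-one | O=C1[C@@]2(C)CCC3(OCCO3)C(C)(C)[C@H]2C[C@H](C(C)=C)C1C | intermediate
8 | α-methoxyhydroperoxide from 7 | O=C1[C@@]2(C)CCC3(OCCO3)C(C)(C)[C@H]2C[C@H](C(C)(OC)OO)C1C | intermediate
9 | 3,3-ethylenedioxy-4,4,8ξ,10β-tetramethyl-5β-H-decalin-9-one | O=C1[C@@]2(C)CCC3(OCCO3)C(C)(C)[C@H]2CCC1C | intermediate
10 | potassium C8=C9 enolate of 9 | [K]OC=1[C@@]2(C)CCC3(OCCO3)C(C)(C)[C@H]2CCC=1C | intermediate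
11 | C9 enol triflate | O=S(=O)(OC=1[C@@]2(C)CCC3(OCCO3)C(C)(C)[C@H]2CCC=1C)C(F)(F)F | intermediate
12 | ketal alkene | C=1[C@@]2(C)CCC3(OCCO3)C(C)(C)[C@H]2CCC=1C | intermediate
13 | (4aR,8aS)-1,1,4a,6-tetramethyl-3,4,4a,7,8,8a-hexahydronaphthalen-2(1H)-one | C=1[C@@]2(C)CCC(=O)C(C)(C)[C@H]2CCC=1C | intermediate
14 | 9β-bromo-8α-hydroxy ketone | Br[C@@H]1[C@@]2(C)CCC(=O)C(C)(C)[C@H]2CC[C@@]1(C)O | intermediate
15 | C13 hydroxy aldehyde | O=CCC[C@@H]1[C@@]2(C)CCC(=O)C(C)(C)[C@H]2CC[C@@]1(C)O | intermediate
16 | 1,1-dichloroalkene (C1–C14 half) | ClC(Cl)=CCC[C@@H]1[C@@]2(C)CCC(=O)C(C)(C)[C@H]2CC[C@@]1(C)O | intermediate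
17 | geranyl acetate | CC(C)=CCC/C(C)=C/COC(C)=O | starting material
18 | secondary ozonide of the 6,7-double bond | CC(=O)OC/C=C(\C)CCC1OOC(C)(C)O1 | intermediate
19 | (E)-6-acetoxy-4-methylhex-4-enal | CC(=O)OC/C=C(\C)CCC=O | intermediate
20 | methyl (2E,6E)-8-acetoxy-2,6-dimethylocta-2,6-dienoate | COC(=O)/C(C)=C/CC/C(C)=C/COC(C)=O | intermediate
21 | methyl (2E,6E)-8-hydroxy-2,6-dimethylocta-2,6-dienoate | COC(=O)/C(C)=C/CC/C(C)=C/CO | intermediate
22 | methyl (2E,6E)-2,6-dimethyl-8-oxoocta-2,6-dienoate | COC(=O)/C(C)=C/CC/C(C)=C/C=O | intermediate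
23 | methyl (2E,6E)-2,6-dimethylnona-2,6,8-trienoate | COC(=O)/C(C)=C/CC/C(C)=C/C=C | intermediate
24 | methyl (2E,6E)-9-(9-borabicyclo[3.3.1]nonan-9-yl)-2,6-dimethylnona-2,6-dienoate | COC(=O)/C(C)=C/CC/C(C)=C/CCB1C2CCCC1CCC2 | intermediate
25 | (13Z)-14-chloro analogue of 26 (Cl in place of CH3-14) | COC(=O)/C(C)=C/CC/C(C)=C/CC/C(Cl)=C/CC[C@@H]1[C@@]2(C)CCC(=O)C(C)(C)[C@H]2CC[C@@]1(C)O | intermediate
26 | myrrhanone B methyl ester | COC(=O)/C(C)=C/CC/C(C)=C/CC/C(C)=C/CC[C@@H]1[C@@]2(C)CCC(=O)C(C)(C)[C@H]2CC[C@@]1(C)O | intermediate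
27 | lithium carboxylate of 28 | [Li+].[O-]C(=O)/C(C)=C/CC/C(C)=C/CC/C(C)=C/CC[C@@H]1[C@@]2(C)CCC(=O)C(C)(C)[C@H]2CC[C@@]1(C)O | intermediate
28 | myrrhanone B (5S,8R,9R,10S; 13E,17E,21E) | C/C(=C\CC/C(C)=C/CC[C@@H]1[C@@]2(C)CCC(=O)C(C)(C)[C@H]2CC[C@@]1(C)O)CC/C=C(\C)C(=O)O | target

**Counts and risks**

Total step count: 17. Longest linear sequence: 12 steps (steps 1–10, 16, 17).

Three steps most likely to fail:

**Step 2.** Both partners are hindered. The cycloaddition may stall, the diene may be lost by protodesilylation or oligomerisation, or the process may stop after the first C–C bond and lose the enol silane that differentiates C3 from C9.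

The fallback sets out from 3 and 2 and returns at 7. Carvone 3 is methylated first at its α′ carbon, the future C8 (LiN(iPr)2, MeI), to give 6-methylcarvone F1. F1 and 2 are then combined with stoichiometric TiCl4 in CH2Cl2 at −78 °C in a deliberately stepwise Mukaiyama–Michael addition and intramolecular Michael ring closure. The C4 terminus adds to C5 anti to the isopropenyl group, and the C10 enolate closes onto the tethered vinyl ketone on the tether-bearing face. Aqueous work-up gives the A/B-cis diketone F2. In F2 the C9 ketone is flanked by a quaternary and a tertiary carbon, so ketalisation (HOCH2CH2OH, p-TsOH) should take place only at C3 and give 7.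

**Step 9.** The hindered C9 radical may be reduced by the silane before it adds, and acrolein may telomerise or be consumed by the chain carrier.

The fallback sets out from 14 and returns at 15. A Keck allylation (Bu3SnCH2CH=CH2, AIBN, benzene, 80 °C) transfers an allyl group by addition–fragmentation, without a competing hydride donor, and gives the 9β-allyl ketol F3. Hydroboration of the terminal olefin with 9-BBN-H and oxidation with NaBO3 give the primary alcohol F4. TEMPO/PhI(OAc)2 then oxidises only the primary hydroxyl to give 15.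

**Step 16.** The first coupling may run on to double alkylation. The second oxidative addition may be slowed by boron and phosphate residues left in the flask. The alkenylpalladium intermediate may isomerise and erode the olefin geometry.

The fallback sets out from 15 and 23 and returns at 26. It forms the same C14–C15 bond with reversed polarity.
- Aldehyde 15 is treated with lithiated 1,1-bis(pinacolatoboryl)ethane (lithium 2,2,6,6-tetramethylpiperidide, THF, −78 °C to rt; boron-Wittig olefination). This should give the trisubstituted alkenylboronate F5 with Bpin trans to C12.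
- Triene ester 23 is hydroborated with 9-BBN-H and oxidised (NaBO3) to the homoallylic alcohol F6, which is converted (CBr4, PPh3) into the primary bromide F7.
- An alkyl-bromide Suzuki–Miyaura coupling of F5 and F7 (Pd(OAc)2, P(t-Bu)2Me, KOt-Bu, t-AmOH, rt) then joins C14 and C15 with retention and gives 26.

**Further compounds**

F1 | step 2 | 6-methylcarvone, (5S)-2,6-dimethyl-5-(prop-1-en-2-yl)cyclohex-2-en-1-one (C6 epimers) | CC1=CC[C@H](C(C)=C)C(C)C1=O
F2 | step 2 | A/B-cis 7β-isopropenyl-4,4,8ξ,10β-tetramethyl-5β-H-decalin-3,9-dione | O=C1[C@@]2(C)CCC(=O)C(C)(C)[C@H]2C[C@H](C(C)=C)C1C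
F3 | step 9 | 9β-allyl-8α-hydroxy-4,4,8β,10β-tetramethyl-5β-H-decalin-3-one | C=CC[C@@H]1[C@@]2(C)CCC(=O)C(C)(C)[C@H]2CC[C@@]1(C)O
F4 | step 9 | 8α-hydroxy-9β-(3-hydroxypropyl)-4,4,8β,10β-tetramethyl-5β-H-decalin-3-one | OCCC[C@@H]1[C@@]2(C)CCC(=O)C(C)(C)[C@H]2CC[C@@]1(C)O
F5 | step 16 | C14 pinacol alkenylboronate (Bpin trans to C12) | CC1(C)OB(OC1(C)C)/C(C)=C/CC[C@@H]1[C@@]2(C)CCC(=O)C(C)(C)[C@H]2CC[C@@]1(C)O
F6 | step 16 | methyl (2E,6E)-9-hydroxy-2,6-dimethylnona-2,6-dienoate | COC(=O)/C(C)=C/CC/C(C)=C/CCO
F7 | step 16 | methyl (2E,6E)-9-bromo-2,6-dimethylnona-2,6-dienoate | COC(=O)/C(C)=C/CC/C(C)=C/CCBr
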